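**Plan**

- Retrosynthesis: the C13=C14 alkene is cut first (olefination of a C13 methyl ketone), then the acyl C–O bonds at O6 and O7 and the C7–O bond (hydroxylation of a C6-ketone dienolate). Ring B is then opened at C6–C7 and C8–C9, and the remaining cyclobutanone at C9–C11 and at C5–C6/C9–C10.
- Enabling feature: in ring B the oxygen-bearing C6 sits on ring-fusion carbon C5 and the C7–C8(CH3) pair adjoins C9. This is the pattern left when propyne is inserted into the C6–C9 bond of a cyclobutanone fused to ring A across C5–C10.
- Forward order: ring A is bought as 2,2,6-trimethylcyclohexanone; the four-membered ring is fused on by a keteniminium [2+2]; the C9 chain is added by hydrazone alkylation; ring B arises by nickel-catalysed two-carbon ring expansion; C5, C7 and C6 are then adjusted and acylated, and the side chain is finished last.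
- Stereochemistry: C10 comes from the C2-symmetric pyrrolidine auxiliary in the [2+2] (cis fusion by suprafacial addition). C5 is set by base equilibration to the trans-decalin. The 7α-oxygen (oxidant) and the 6β-oxygen (hydride) both follow from reagent approach on the α face, away from the axial C10 and C4β methyl groups. 13E comes from the Horner–Wadsworth–Emmons reaction.

Key step: step 7

Remark: labdane numbering is used for all intermediates (ring A = C1–C5 with C10, ring B = C5–C10, chain C11–C16 on C9).
Remark: the amine is used as the enantiomer that delivers the cyclobutanone with the C10 configuration of the target; one calibration run settles the choice.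
Remark: the chain is put on C9 after the cycloaddition because a ketal oxygen in a keteniminium side chain could reach the cumulene carbon through a six-membered ring; compounds 16, 17 and 19 are C9 epimer mixtures, which is harmless because C9 becomes sp2 in step 9.

**Route**

Step 1
Reactants: 1 2,2,6-trimethylcyclohexanone; 2 N-phenylbis(trifluoromethanesulfonimide)
Product: 4 2,6,6-trimethylcyclohex-1-en-1-yl trifluoromethanesulfonate, via lithium enolate 3 (not isolated)
Conditions: LiN(iPr)2, THF, −78 to 0 °C; then 2, 0 °C to rt
Reagents that add atoms: N-phenylbis(trifluoromethanesulfonimide), O=S(=O)(N(c1ccccc1)S(=O)(=O)C(F)(F)F)C(F)(F)F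
Why: Only one α-carbon of ketone 1 carries a hydrogen, so a single enolate forms and its O-sulfonylation (enol triflate formation) fixes the later alkene between the methyl-bearing carbon and the former carbonyl carbon.

Step 2
Reactants: 4 2,6,6-trimethylcyclohex-1-en-1-yl trifluoromethanesulfonate
Product: 5 1,3,3-trimethylcyclohexene
Conditions: Pd(OAc)2 (cat.), PPh3, HCO2H, Bu3N, DMF, 60 °C
Reagents that add atoms: none
Why: Palladium-catalysed formate reduction of the enol triflate (oxidative addition, formate-to-hydride exchange with loss of CO2, reductive elimination) replaces OTf by H without the cationic intermediates that would cause Wagner–Meerwein methyl shifts in an acid dehydration.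

Step 3
Reactants: 6 trans-2,5-dimethylpyrrolidine; 7 acetyl chloride
Product: 8 1-(trans-2,5-dimethylpyrrolidin-1-yl)ethan-1-one
Conditions: Et3N, CH2Cl2, 0 °C
Reagents that add atoms: acetyl chloride, CC(=O)Cl
Why: Straightforward N-acylation of the secondary amine by the acid chloride gives the tertiary amide needed for keteniminium formation.

Step 4
Reactants: 8 1-(trans-2,5-dimethylpyrrolidin-1-yl)ethan-1-one (enantiomer as required for 11); 5 1,3,3-trimethylcyclohexene
Product: 11 (1R,6R)-1,5,5-trimethylbicyclo[4.2.0]octan-7-one (cis-fused; H5 and the C10 methyl both β), via keteniminium triflate 9 (not isolated), via cyclobutaniminium triflate 10 (not isolated)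
Conditions: Tf2O, 2,4,6-collidine, ClCH2CH2Cl, −20 to 80 °C; then H2O, 80 °C
Reagents that add atoms: amide 8, CC(=O)N1C(C)CCC1C; water, O
Why: Amide activation gives the keteniminium ion (keteniminium–alkene [2+2] cycloaddition), whose central carbon bonds to the less substituted alkene carbon C5 while its CH2 terminus closes on the tertiary C10, so the fusion is necessarily cis, the C2-symmetric auxiliary selects the alkene face and thereby sets C10, and hydrolysis of the iminium salt releases the ketone and the recoverable amine.

Step 5
Reactants: 11 (1R,6R)-1,5,5-trimethylbicyclo[4.2.0]octan-7-one; 12 1,1-dimethylhydrazine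
Product: 13 N,N-dimethylhydrazone of ketone 11
Conditions: 12 (excess), AcOH (cat.), EtOH, 70 °C
Reagents that add atoms: 1,1-dimethylhydrazine, CN(C)N
Why: Condensation of the strained ketone with the hydrazine (hydrazone formation) masks the electrophilic carbonyl and provides access to a strongly nucleophilic azaenolate.

Step 6
Reactants: 13 N,N-dimethylhydrazone of ketone 11; 14 2-(2-bromoethyl)-2-methyl-1,3-dioxolane
Product: 17 (1R,6R)-8-[2-(2-methyl-1,3-dioxolan-2-yl)ethyl]-1,5,5-trimethylbicyclo[4.2.0]octan-7-one (C8 epimers; C8 = labdane C9), via lithium azaenolate 15 (not isolated), via alkylated hydrazone 16 (not isolated)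
Conditions: LiN(iPr)2, THF, 0 °C; 14, −78 to 0 °C; then aq. CuCl2, pH 7 phosphate buffer, THF, rt
Reagents that add atoms: 2-(2-bromoethyl)-2-methyl-1,3-dioxolane, CC1(CCBr)OCCO1; water, O
Why: Deprotonation occurs at the only α-methylene (C9), the azaenolate is alkylated by the primary bromide (hydrazone azaenolate alkylation), and neutral copper-assisted hydrolysis returns the ketone with the ketal intact.

Step 7
Reactants: 17 (1R,6R)-8-[2-(2-methyl-1,3-dioxolan-2-yl)ethyl]-1,5,5-trimethylbicyclo[4.2.0]octan-7-one; 18 propyne
Product: 19 13,13-ethylenedioxy-14,15-dinor-5β-labd-7-en-6-one (cis-fused; C9 epimers)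
Conditions: Ni(cod)2 (cat.), PCy3, toluene, 100 °C, closed vessel; 18 (excess) fed slowly as a toluene solution
Reagents that add atoms: propyne, CC#C
Why: Zerovalent nickel couples the C6 carbonyl and propyne by oxidative cyclisation to a spiro oxanickelacyclopentene in which C6 is bonded to the unsubstituted alkyne carbon (C7) and nickel to the methyl-bearing carbon (C8); β-carbon elimination, driven by release of cyclobutane strain, then moves C9 to nickel and reductive elimination forms C8–C9. The closest known reaction type is the nickel-catalysed intermolecular insertion of alkynes into cyclobutanones to give cyclohex-2-enones. Ring B closes as a formal [4+2] ring expansion, its last bond (C8–C9) being made by C(sp3)–C(sp2) reductive elimination from a seven-membered nickelacycle. No stereocentre is created: C5 and C10 are untouched and C9 migrates with retention, so the cis fusion of 17 is carried into 19. The step needs three selectivities: bonding of C6 to the terminal alkyne carbon, secured by the preference of the oxidative cyclisation for the unhindered CH terminus; cleavage of C6–C9 rather than C6–C5, favoured because C5 lies between the quaternary carbons C4 and C10 and would give the more hindered alkylnickel; and cross-coupling ahead of propyne oligomerisation, which slow feeding at low stationary alkyne concentration is meant to secure.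

Step 8
Reactants: 19 13,13-ethylenedioxy-14,15-dinor-5β-labd-7-en-6-one
Product: 20 13,13-ethylenedioxy-14,15-dinorlabd-7-en-6-one (trans-fused; H5 α)
Conditions: NaOMe, MeOH, 60 °C
Reagents that add atoms: none
Why: Reversible enolisation toward C5 (base-mediated epimerisation α to the ketone) should let the ring fusion relax from the cis- to the more stable trans-decalin, while any equilibration at C9 or of the double bond position is without consequence for step 9.

Step 9
Reactants: 20 13,13-ethylenedioxy-14,15-dinorlabd-7-en-6-one; 22 2-(phenylsulfonyl)-3-phenyloxaziridine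
Product: 23 13,13-ethylenedioxy-7α-hydroxy-14,15-dinorlabd-8-en-6-one, via potassium dienolate 21 (not isolated)
Conditions: KOtBu, THF, 0 °C; then 22, −78 °C; AcOH quench at −78 °C
Reagents that add atoms: 2-(phenylsulfonyl)-3-phenyloxaziridine, O=S(=O)(N1OC1c1ccccc1)c1ccccc1
Why: Under equilibrating alkoxide conditions the enone is converted into the most stable, linearly conjugated dienolate (γ-deprotonation at C9), which is oxidised at its α-carbon C7 by the N-sulfonyloxaziridine (Davis α-hydroxylation) on the α face, opposite the axial C10 and C4β methyl groups, leaving the double bond at C8–C9.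

Step 10
Reactants: 23 13,13-ethylenedioxy-7α-hydroxy-14,15-dinorlabd-8-en-6-one; 24 3-methylbutanoyl chloride
Product: 25 13,13-ethylenedioxy-6-oxo-14,15-dinorlabd-8-en-7α-yl 3-methylbutanoate
Conditions: pyridine, DMAP (cat.), CH2Cl2, 0 °C
Reagents that add atoms: 3-methylbutanoyl chloride, CC(C)CC(=O)Cl
Why: DMAP-catalysed acylation of the secondary allylic alcohol by the acid chloride proceeds under base mild enough to avoid isomerisation of the α-ketol.

Step 11
Reactants: 25 13,13-ethylenedioxy-6-oxo-14,15-dinorlabd-8-en-7α-yl 3-methylbutanoate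
Product: 26 13,13-ethylenedioxy-6β-hydroxy-14,15-dinorlabd-8-en-7α-yl 3-methylbutanoate
Conditions: NaBH4, MeOH–THF, −20 °C
Reagents that add atoms: none
Why: Borohydride reduction of the ketone should occur from the α face because the β face of C6 is screened by the syn-axial C10 and C4β methyl groups, giving the axial 6β-alcohol, whose trans-diaxial relation to the 7α-ester disfavours acyl migration.

Step 12
Reactants: 26 13,13-ethylenedioxy-6β-hydroxy-14,15-dinorlabd-8-en-7α-yl 3-methylbutanoate; 27 acetic anhydride
Product: 28 6β-acetoxy-13,13-ethylenedioxy-14,15-dinorlabd-8-en-7α-yl 3-methylbutanoate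
Conditions: Et3N, DMAP, CH2Cl2, 40 °C
Reagents that add atoms: acetic anhydride, CC(=O)OC(C)=O
Why: DMAP-catalysed acetylation (nucleophilic acyl transfer) is strong enough to esterify the hindered axial 6β-hydroxyl without disturbing the ketal.

Step 13
Reactants: 28 6β-acetoxy-13,13-ethylenedioxy-14,15-dinorlabd-8-en-7α-yl 3-methylbutanoate
Product: 29 6β-acetoxy-13-oxo-14,15-dinorlabd-8-en-7α-yl 3-methylbutanoate
Conditions: PPTS, acetone–H2O, 50 °C
Reagents that add atoms: water, O
Why: Mild acid-catalysed hydrolysis of the dioxolane (ketal deprotection) frees the C13 methyl ketone while the acetate, the allylic ester and the tetrasubstituted alkene are left untouched.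

Step 14
Reactants: 29 6β-acetoxy-13-oxo-14,15-dinorlabd-8-en-7α-yl 3-methylbutanoate; 30 allyl (diethoxyphosphoryl)acetate
Product: 31 allyl (13E)-6β-acetoxy-7α-(3-methylbutanoyloxy)labda-8,13-dien-15-oate
Conditions: NaH, THF, 0 °C; then 29, 50 °C
Reagents that add atoms: allyl (diethoxyphosphoryl)acetate, C=CCOC(=O)CP(=O)(OCC)OCC
Why: Horner–Wadsworth–Emmons olefination of the only ketone by the stabilised phosphonate anion places the ester trans to the larger C12 chain and so should favour the 13E alkene (the Z isomer being removed by chromatography), while the weakly basic anion spares the two ring esters.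

Step 15
Reactants: 31 allyl (13E)-6β-acetoxy-7α-(3-methylbutanoyloxy)labda-8,13-dien-15-oate
Product: 32 (13E)-6β-acetoxy-7α-(3-methylbutanoyloxy)labda-8,13-dien-15-oic acid (5S,6S,7S,10S)
Conditions: Pd(PPh3)4 (cat.), morpholine, THF, rt; dilute citric acid work-up
Reagents that add atoms: none
Why: Zerovalent palladium ionises the unhindered allyl ester to a π-allyl complex that is captured by morpholine (Tsuji–Trost deallylation), freeing the acid under neutral conditions that leave the acetate and the hindered ring allylic ester intact.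

**Compound list**

1 | 2,2,6-trimethylcyclohexanone (racemic) | CC1CCCC(C)(C)C1=O | starting material
2 | N-phenylbis(trifluoromethanesulfonimide) | O=S(=O)(N(c1ccccc1)S(=O)(=O)C(F)(F)F)C(F)(F)F | starting material
3 | lithium 2,6,6-trimethylcyclohex-1-en-1-olate | [Li+].CC1=C([O-])C(C)(C)CCC1 | intermediate
4 | 2,6,6-trimethylcyclohex-1-en-1-yl trifluoromethanesulfonate | CC1=C(OS(=O)(=O)C(F)(F)F)C(C)(C)CCC1 | intermediate
5 | 1,3,3-trimethylcyclohexene | CC1=CC(C)(C)CCC1 | intermediate
6 | trans-2,5-dimethylpyrrolidine (one enantiomer; the SMILES of 6 and 8–10 omit the stereocentres of this auxiliary) | CC1CCC(C)N1 | starting material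
7 | acetyl chloride | CC(=O)Cl | starting material
8 | 1-(trans-2,5-dimethylpyrrolidin-1-yl)ethan-1-one | CC(=O)N1C(C)CCC1C | intermediate
9 | trans-1-ethenylidene-2,5-dimethylpyrrolidinium triflate (keteniminium triflate) | C=C=[N+]1C(C)CCC1C.[O-]S(=O)(=O)C(F)(F)F | intermediate
10 | cyclobutaniminium triflate (iminium of ketone 11 with the auxiliary amine) | [N+]3(=C1C[C@@]2(C)CCCC(C)(C)[C@@H]12)C(C)CCC3C.[O-]S(=O)(=O)C(F)(F)F | intermediate
11 | (1R,6R)-1,5,5-trimethylbicyclo[4.2.0]octan-7-one (cis-fused; C7 = labdane C6) | O=C1C[C@@]2(C)CCCC(C)(C)[C@@H]12 | intermediate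
12 | 1,1-dimethylhydrazine | CN(C)N | starting material
13 | N,N-dimethylhydrazone of 11 | CN(C)N=C1C[C@@]2(C)CCCC(C)(C)[C@@H]12 | intermediate
14 | 2-(2-bromoethyl)-2-methyl-1,3-dioxolane | CC1(CCBr)OCCO1 | starting material
15 | lithium azaenolate of 13 (deprotonated at labdane C9) | [Li+].CN(C)[N-]C1=C[C@@]2(C)CCCC(C)(C)[C@@H]12 | intermediate
16 | N,N-dimethylhydrazone of 17 (C9 epimers) | CN(C)N=C1C(CCC3(C)OCCO3)[C@@]2(C)CCCC(C)(C)[C@@H]12 | intermediate
17 | (1R,6R)-8-[2-(2-methyl-1,3-dioxolan-2-yl)ethyl]-1,5,5-trimethylbicyclo[4.2.0]octan-7-one (cis-fused; C8 epimers, C8 = labdane C9) | O=C1C(CCC3(C)OCCO3)[C@@]2(C)CCCC(C)(C)[C@@H]12 | intermediate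
18 | propyne | CC#C | starting material
19 | 13,13-ethylenedioxy-14,15-dinor-5β-labd-7-en-6-one (cis-fused, 10β-methyl; C9 epimers) | O=C1C=C(C)C(CCC3(C)OCCO3)[C@@]2(C)CCCC(C)(C)[C@@H]12 | intermediate
20 | 13,13-ethylenedioxy-14,15-dinorlabd-7-en-6-one (trans-fused, 5α-H, 10β-methyl; C9 configuration immaterial) | O=C1C=C(C)C(CCC3(C)OCCO3)[C@@]2(C)CCCC(C)(C)[C@H]12 | intermediate
21 | potassium 6,8-dienolate of 20 (C6–O, C6=C7, C8=C9) | [K+].[O-]C1=CC(C)=C(CCC3(C)OCCO3)[C@@]2(C)CCCC(C)(C)[C@H]12 | intermediate
22 | 2-(phenylsulfonyl)-3-phenyloxaziridine (racemic) | O=S(=O)(N1OC1c1ccccc1)c1ccccc1 | starting material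
23 | 13,13-ethylenedioxy-7α-hydroxy-14,15-dinorlabd-8-en-6-one | O=C1[C@@H](O)C(C)=C(CCC3(C)OCCO3)[C@@]2(C)CCCC(C)(C)[C@H]12 | intermediate
24 | 3-methylbutanoyl chloride | CC(C)CC(=O)Cl | starting material
25 | 13,13-ethylenedioxy-6-oxo-14,15-dinorlabd-8-en-7α-yl 3-methylbutanoate | O=C1[C@@H](OC(=O)CC(C)C)C(C)=C(CCC3(C)OCCO3)[C@@]2(C)CCCC(C)(C)[C@H]12 | intermediate
26 | 13,13-ethylenedioxy-6β-hydroxy-14,15-dinorlabd-8-en-7α-yl 3-methylbutanoate | O[C@@H]1[C@@H](OC(=O)CC(C)C)C(C)=C(CCC3(C)OCCO3)[C@@]2(C)CCCC(C)(C)[C@H]12 | intermediate
27 | acetic anhydride | CC(=O)OC(C)=O | starting material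
28 | 6β-acetoxy-13,13-ethylenedioxy-14,15-dinorlabd-8-en-7α-yl 3-methylbutanoate | CC(=O)O[C@@H]1[C@@H](OC(=O)CC(C)C)C(C)=C(CCC3(C)OCCO3)[C@@]2(C)CCCC(C)(C)[C@H]12 | intermediate
29 | 6β-acetoxy-13-oxo-14,15-dinorlabd-8-en-7α-yl 3-methylbutanoate | CC(=O)O[C@@H]1[C@@H](OC(=O)CC(C)C)C(C)=C(CCC(C)=O)[C@@]2(C)CCCC(C)(C)[C@H]12 | intermediate
30 | allyl (diethoxyphosphoryl)acetate | C=CCOC(=O)CP(=O)(OCC)OCC | starting material
31 | allyl (13E)-6β-acetoxy-7α-(3-methylbutanoyloxy)labda-8,13-dien-15-oate | CC(=O)O[C@@H]1[C@@H](OC(=O)CC(C)C)C(C)=C(CC/C(C)=C/C(=O)OCC=C)[C@@]2(C)CCCC(C)(C)[C@H]12 | intermediate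
32 | (5S,6S,7S,10S,13E)-6-acetoxy-7-(3-methylbutanoyloxy)labda-8,13-dien-15-oic acid (6β-OAc, 7α-O-isovaleryl) | CC(=O)O[C@@H]1[C@@H](OC(=O)CC(C)C)C(C)=C(CC/C(C)=C/C(=O)O)[C@@]2(C)CCCC(C)(C)[C@H]12 | target

**Step count and risks**

Total step count: 15. Longest linear sequence: 14 steps (steps 1, 2 and 4–15, from ketone 1); step 3 is a one-step branch.

Steps most likely to fail:

1. Step 7. Oligomerisation and cyclotrimerisation of the terminal alkyne on nickel may outrun the oxidative cyclisation with the hindered carbonyl, or β-carbon elimination may transfer C5 instead of C9 to the metal. The fallback sets out from 17 and comes back at 19, making the same two bonds one at a time. Addition of LiC≡CCH3 (CeCl3, THF, −78 °C) to the carbonyl of 17 forms C6–C7 and gives the tertiary propargylic cyclobutanol F1. Hydroxyl-directed trans-hydroalumination with NaAlH2(OCH2CH2OMe)2 followed by I2 gives the (Z)-iodoalkenyl cyclobutanol F2, with iodine on C8 and cis to C6. Pd(OAc)2 with a bulky phosphine and Cs2CO3 in toluene at 80 °C should then effect oxidative addition into the C8–I bond, formation of the palladium alkoxide, strain-driven β-carbon elimination of C9 and C8–C9 reductive elimination, giving 19.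

2. Step 4. First bond formation at the neopentyl alkene carbon C5 may be slow enough for the keteniminium ion to decompose, or the auxiliary may discriminate the alkene faces poorly. The fallback sets out from 5 and comes back at 17. Dichloroketene, generated from Cl3CCOCl and Zn in Et2O, adds to 5 with the same regiochemistry and gives the racemic dichlorocyclobutanone F3. Zn in AcOH removes both chlorine atoms to give the racemic ketone F4. Condensation with (S)-1-amino-2-(methoxymethyl)pyrrolidine (SAMP) gives the SAMP hydrazone F5 of the needed enantiomer and its diastereomer F6, which are separated by chromatography. F5 is deprotonated and alkylated with 14 as in step 6 to the alkylated SAMP hydrazone F7, whose copper-assisted hydrolysis returns 17.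

3. Step 9. Enolisation toward C5 or toward the C8 methyl group may compete with γ-deprotonation at C9, so that oxygen is delivered to the wrong carbon, or the α-ketol may enolise further and be over-oxidised. The fallback sets out from 20 and comes back at 23; it first moves the double bond out of conjugation. Treatment of 20 with KOtBu in THF followed by inverse quench into cold aqueous AcOH protonates the dienolate at C7 and gives the β,γ-unsaturated ketone F8. Its C7 methylene, now both α to the ketone and allylic, is deprotonated selectively with LiN(SiMe3)2 at −78 °C to the lithium dienolate F9, which is hydroxylated with 22 as before to give 23.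

Further compounds
F1 | step 7 | tertiary propargylic cyclobutanol from 17 (7-(prop-1-yn-1-yl)bicyclo[4.2.0]octan-7-ol with the C8 chain) | CC#CC1(O)C(CCC3(C)OCCO3)[C@@]2(C)CCCC(C)(C)[C@@H]12
F2 | step 7 | (Z)-2-iodoprop-1-en-1-yl cyclobutanol (iodine on labdane C8, cis to C6) | C/C(I)=C/C1(O)C(CCC3(C)OCCO3)[C@@]2(C)CCCC(C)(C)[C@@H]12
F3 | step 4 | racemic cis-8,8-dichloro-1,5,5-trimethylbicyclo[4.2.0]octan-7-one | O=C1C(Cl)(Cl)C2(C)CCCC(C)(C)C12
F4 | step 4 | racemic cis-1,5,5-trimethylbicyclo[4.2.0]octan-7-one | O=C1CC2(C)CCCC(C)(C)C12
F5 | step 4 | SAMP hydrazone of (1R,6R)-ketone 11 | COC[C@@H]1CCCN1N=C1C[C@@]2(C)CCCC(C)(C)[C@@H]12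
F6 | step 4 | SAMP hydrazone of the (1S,6S)-ketone (diastereomer of F5) | COC[C@@H]1CCCN1N=C1C[C@]2(C)CCCC(C)(C)[C@H]12
F7 | step 4 | SAMP hydrazone of 17 (C9 epimers) | COC[C@@H]1CCCN1N=C1C(CCC3(C)OCCO3)[C@@]2(C)CCCC(C)(C)[C@@H]12
F8 | step 9 | 13,13-ethylenedioxy-14,15-dinorlabd-8-en-6-one | O=C1CC(C)=C(CCC3(C)OCCO3)[C@@]2(C)CCCC(C)(C)[C@H]12
F9 | step 9 | lithium 6,8-dienolate of F8 | [Li+].[O-]C1=CC(C)=C(CCC3(C)OCCO3)[C@@]2(C)CCCC(C)(C)[C@H]12
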